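**Strategy.** The six-membered carbocycle C1–C6 and its exocyclic carbon C7 are the ring and carboxyl carbon of methyl benzoate, and the cis C5–O/C6–O pair next to C1 is an ortho,meta cis-dihydrodiol. One whole-cell toluene dioxygenase oxidation of methyl benzoate (used as bought, no prior chemistry) therefore forms both C–O bonds, both stereocentres and a diene whose C1=C2 bond is deactivated by the ester. The free diol then steers OsO4·TMEDA to the same face of C3=C4 (all-cis tetrol). Kinetic acetonation, DIBAL-H reduction and two site-selective benzoylations (O7, then O5) finish the target.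

Key step: step 1

Remark on numbering and configuration: C1 is the ring alkene carbon bearing C7, C2 the alkene CH, C3–C6 the four carbinol carbons, and O3–O7 the oxygens on C3–C7. It is assumed that toluene dioxygenase oxidises methyl benzoate with the same facial sense as toluene, giving the (5S,6R)-diol, which is the configuration the target needs at C5 and C6. The target is (3S,4S,5R,6R) with all four ring oxygens cis.

**Step 1**
Reactants: 1 methyl benzoate
Product: 2 methyl (5S,6R)-5,6-dihydroxycyclohexa-1,3-diene-1-carboxylate
Conditions: E. coli JM109(pDTG601) whole cells (toluene dioxygenase, IPTG-induced), glucose feed, air, mineral salts medium pH 7, 30–35 °C; EtOAc extraction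
Reagents that add atoms: dioxygen, O=O
Why: Electrons from cellular NADH pass through the reductase, the ferredoxin and the Rieske [2Fe–2S] cluster to the mononuclear non-heme iron of the oxygenase, which binds O2 and transfers both oxygen atoms to one face of the ortho,meta bond, forming C5–O and C6–O in one event and leaving the C1=C2–C3=C4 diene. The closest known reaction type is the dioxygenase-mediated dearomatising cis-dihydroxylation of monosubstituted benzenes, which is established for benzoate esters. No ring is closed; the carbocycle and C7 come intact from the arene. C5 (S) and C6 (R) are both set by the enzyme pocket, which presents one arene face to iron with the substituent held where methyl sits in toluene, so the same absolute sense as in the toluene diol should result. The step needs ortho,meta regioselectivity and a single enantiomer, both secured by the active site; the ester also stabilises the diol against dehydration and keeps C1=C2 electron-poor for step 2.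

**Step 2**
Reactants: 2 methyl (5S,6R)-5,6-dihydroxycyclohexa-1,3-diene-1-carboxylate
Product: 4 methyl (3S,4S,5R,6R)-3,4,5,6-tetrahydroxycyclohex-1-ene-1-carboxylate, via osmate ester TMEDA chelate 3 (not isolated)
Conditions: OsO4 (1.05 equiv), TMEDA (1.1 equiv), CH2Cl2, −78 °C; then HCl, MeOH, rt
Reagents that add atoms: osmium tetroxide, O=[Os](=O)(=O)=O
Why: Hydroxyl-directed dihydroxylation: the OsO4·TMEDA adduct is a strong hydrogen-bond acceptor and should be delivered by the allylic O5–H (O6–H lies on the same face) in a [3+2] addition to the electron-richer C3=C4 bond, setting C3 and C4 cis to O5/O6, while the ester-conjugated trisubstituted C1=C2 bond reacts more slowly; acid methanolysis then releases the diol from the hexavalent-osmium glycolate, and the methyl ester cannot be scrambled by methanol.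

**Step 3**
Reactants: 4 methyl (3S,4S,5R,6R)-3,4,5,6-tetrahydroxycyclohex-1-ene-1-carboxylate; 5 2-methoxypropene
Product: 6 methyl (3S,4R,5R,6R)-5,6-dihydroxy-3,4-(isopropylidenedioxy)cyclohex-1-ene-1-carboxylate
Conditions: 2-methoxypropene (1.2 equiv), PPTS (cat.), DMF, 0 °C; Et3N
Reagents that add atoms: 2-methoxypropene, COC(C)=C
Why: Kinetic acetonation: the mixed ketal should form first at the least encumbered allylic O3–H, remote from the ester, and its oxocarbenium ion can only close onto the cis-vicinal O4–H to give the cis-fused dioxolane, whereas O6–H is flanked by the ester-bearing C1; no stereocentre is touched.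

**Step 4**
Reactants: 6 methyl (3S,4R,5R,6R)-5,6-dihydroxy-3,4-(isopropylidenedioxy)cyclohex-1-ene-1-carboxylate
Product: 7 (3S,4R,5R,6R)-1-(hydroxymethyl)-3,4-(isopropylidenedioxy)cyclohex-1-ene-5,6-diol
Conditions: iBu2AlH (DIBAL-H, 5 equiv), CH2Cl2, −78 to −20 °C; aq. potassium sodium tartrate
Reagents that add atoms: none
Why: DIBAL-H 1,2-reduction of the α,β-unsaturated methyl ester to the allylic alcohol (the two hydroxyls are first converted into aluminium alkoxides, hence the excess); the ketal and all four stereocentres are inert to hydride.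

**Step 5**
Reactants: 7 (3S,4R,5R,6R)-1-(hydroxymethyl)-3,4-(isopropylidenedioxy)cyclohex-1-ene-5,6-diol; 8 benzoyl chloride
Product: 9 [(3S,4R,5R,6R)-5,6-dihydroxy-3,4-(isopropylidenedioxy)cyclohex-1-en-1-yl]methyl benzoate
Conditions: BzCl (1.05 equiv), 2,4,6-collidine, CH2Cl2, −78 to −40 °C
Reagents that add atoms: benzoyl chloride, O=C(Cl)c1ccccc1
Why: Chemoselective acylation (nucleophilic acyl substitution) of the primary allylic O7–H, which should react much faster than the two secondary hydroxyls at low temperature with a hindered pyridine base and no nucleophilic catalyst.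

**Step 6**
Reactants: 9 [(3S,4R,5R,6R)-5,6-dihydroxy-3,4-(isopropylidenedioxy)cyclohex-1-en-1-yl]methyl benzoate; 8 benzoyl chloride
Product: 10 [(3S,4S,5R,6R)-5-(benzoyloxy)-6-hydroxy-3,4-(isopropylidenedioxy)cyclohex-1-en-1-yl]methyl benzoate
Conditions: BzCl (1.1 equiv), Ph2BOCH2CH2NH2 (10 mol %), iPr2NEt, MeCN, rt
Reagents that add atoms: benzoyl chloride, O=C(Cl)c1ccccc1
Why: Borinic-acid-catalysed regioselective monoacylation of a cis-1,2-diol: the tetracoordinate diphenylborinate of the 5,6-diol should be acylated at its more accessible, equatorial-type oxygen, expected to be O5 because O6 is pseudoaxial (it avoids A(1,2) strain with the C1 substituent) and is shielded by CH2OBz, and turnover releases the mono-ester so that over-acylation is suppressed.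

**Step 7**
Reactants: 10 [(3S,4S,5R,6R)-5-(benzoyloxy)-6-hydroxy-3,4-(isopropylidenedioxy)cyclohex-1-en-1-yl]methyl benzoate
Product: 11 [(3S,4S,5R,6R)-5-(benzoyloxy)-3,4,6-trihydroxycyclohex-1-en-1-yl]methyl benzoate (CNP0198957.4)
Conditions: TFA/H2O (9:1), CH2Cl2, 0 °C
Reagents that add atoms: none
Why: Acid-catalysed hydrolysis of the isopropylidene ketal; the benzoates should neither cleave nor migrate under brief cold aqueous acid, and no stereocentre is involved.

**Compound list**
1 | methyl benzoate | COC(=O)c1ccccc1 | starting material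
2 | methyl (5S,6R)-5,6-dihydroxycyclohexa-1,3-diene-1-carboxylate | COC(=O)C1=CC=C[C@H](O)[C@@H]1O | intermediate
3 | cyclic O3,O4-osmate ester of 4, hexavalent-osmium glycolate OsO2(TMEDA), 5-OH and 6-OH free, all-cis | COC(=O)C1=C[C@@H]2O[Os-2]3(=O)(=O)([N+](C)(C)CC[N+]3(C)C)O[C@@H]2[C@H](O)[C@@H]1O | intermediate
4 | methyl (3S,4S,5R,6R)-3,4,5,6-tetrahydroxycyclohex-1-ene-1-carboxylate (all-cis) | COC(=O)C1=C[C@H](O)[C@H](O)[C@H](O)[C@@H]1O | intermediate
5 | 2-methoxypropene | COC(C)=C | starting material
6 | methyl (3S,4R,5R,6R)-5,6-dihydroxy-3,4-(isopropylidenedioxy)cyclohex-1-ene-1-carboxylate | COC(=O)C1=C[C@@H]2OC(C)(C)O[C@@H]2[C@H](O)[C@@H]1O | intermediate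
7 | (3S,4R,5R,6R)-1-(hydroxymethyl)-3,4-(isopropylidenedioxy)cyclohex-1-ene-5,6-diol | OCC1=C[C@@H]2OC(C)(C)O[C@@H]2[C@H](O)[C@@H]1O | intermediate
8 | benzoyl chloride | O=C(Cl)c1ccccc1 | starting material
9 | [(3S,4R,5R,6R)-5,6-dihydroxy-3,4-(isopropylidenedioxy)cyclohex-1-en-1-yl]methyl benzoate | O=C(OCC1=C[C@@H]2OC(C)(C)O[C@@H]2[C@H](O)[C@@H]1O)c1ccccc1 | intermediate
10 | [(3S,4S,5R,6R)-5-(benzoyloxy)-6-hydroxy-3,4-(isopropylidenedioxy)cyclohex-1-en-1-yl]methyl benzoate | O=C(OCC1=C[C@@H]2OC(C)(C)O[C@@H]2[C@H](OC(=O)c3ccccc3)[C@@H]1O)c1ccccc1 | intermediate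
11 | [(3S,4S,5R,6R)-5-(benzoyloxy)-3,4,6-trihydroxycyclohex-1-en-1-yl]methyl benzoate | O=C(OCC1=C[C@H](O)[C@H](O)[C@H](OC(=O)c2ccccc2)[C@@H]1O)c1ccccc1 | target

**Total steps:** 7. **Longest linear sequence:** 7 steps (1 → 11).

**Steps most likely to fail**

Step 3. The ketal may close on the wrong cis-diol pair (O5/O6 or O4/O5), or a second ketal may form, because all four hydroxyls are mutually cis. Fallback: replace reversible ketalisation by an irreversible bridging silylation whose position is fixed by sterics at the first Si–O bond. Setting out from 4, TIPDSCl2 and imidazole in DMF at low temperature should silylate the most accessible O3–H and then close on O4, giving the 3,4-O-(tetraisopropyldisiloxane-1,3-diyl) diol ester F1. DIBAL-H reduction should give the disiloxane-protected triol F2, and low-temperature BzCl/collidine its O7-benzoate F3. Borinate-catalysed benzoylation should then give the O5,O7-dibenzoate F4. HF·pyridine in THF at 0 °C removes the disiloxane and the route is rejoined at 11.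

Step 6. Acylation may occur at the neighbouring O6 hydroxyl, or the benzoate may migrate between O5 and O6. Fallback: block O6 by a tether from O7 instead of relying on reagent discrimination. Setting out from 7, tBu2Si(OTf)2 and 2,6-lutidine should attack the primary O7–H first and can then only close a six-membered ring onto O6, giving the 6,7-O-di-tert-butylsilylene acetonide F5 with O5–H as the sole free hydroxyl. BzCl, DMAP and pyridine give the silylene-protected O5-benzoate F6. HF·pyridine removes the silylene to give the O5-benzoate 6,7-diol F7, and low-temperature BzCl/collidine acylates the primary O7–H, rejoining the route at 10.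

Step 2. Osmylation may take place from the face opposite the hydroxyls if hydrogen-bond delivery is out-competed by sterics, and release of the polar tetrol from osmium may be incomplete. Fallback: switch the control element from hydrogen-bond delivery to neighbouring-group participation. Setting out from 2, 2,2-dimethoxypropane and TsOH in acetone give the 5,6-acetonide of the diene ester F8, which should be used fresh. Woodward cis-hydroxylation (I2, AgOAc, AcOH, rt; then wet AcOH, heat) should form the iodonium ion anti to the ketal, and internal displacement of iodide by the first acetate places both new oxygens on the ketal face. This should give the all-cis 4-O-acetyl hydroxy acetate F9 and its 3-O-acetyl regioisomer F10. HCl in MeOH removes acetate and ketal from both, rejoining the route at 4.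

**Further compounds**
F1 | step 3 | methyl 5,6-dihydroxy-3,4-O-(1,1,3,3-tetraisopropyldisiloxane-1,3-diyl)cyclohex-1-ene-1-carboxylate, all-cis, configuration as in 4 | COC(=O)C1=C[C@@H]2O[Si](C(C)C)(C(C)C)O[Si](C(C)C)(C(C)C)O[C@@H]2[C@H](O)[C@@H]1O
F2 | step 3 | 1-(hydroxymethyl)-3,4-O-(1,1,3,3-tetraisopropyldisiloxane-1,3-diyl)cyclohex-1-ene-5,6-diol, all-cis, configuration as in 7 | OCC1=C[C@@H]2O[Si](C(C)C)(C(C)C)O[Si](C(C)C)(C(C)C)O[C@@H]2[C@H](O)[C@@H]1O
F3 | step 3 | O7-benzoate of F2 | O=C(OCC1=C[C@@H]2O[Si](C(C)C)(C(C)C)O[Si](C(C)C)(C(C)C)O[C@@H]2[C@H](O)[C@@H]1O)c1ccccc1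
F4 | step 3 | O5,O7-dibenzoate of F2 | O=C(OCC1=C[C@@H]2O[Si](C(C)C)(C(C)C)O[Si](C(C)C)(C(C)C)O[C@@H]2[C@H](OC(=O)c3ccccc3)[C@@H]1O)c1ccccc1
F5 | step 6 | 6,7-O-(di-tert-butylsilylene) derivative of 7, O5–H free | CC(C)(C)[Si]1(C(C)(C)C)OCC2=C[C@@H]3OC(C)(C)O[C@@H]3[C@H](O)[C@@H]2O1
F6 | step 6 | O5-benzoate of F5 | CC(C)(C)[Si]1(C(C)(C)C)OCC2=C[C@@H]3OC(C)(C)O[C@@H]3[C@H](OC(=O)c4ccccc4)[C@@H]2O1
F7 | step 6 | O5-benzoate of 7 (O6–H and O7–H free, 3,4-acetonide) | OCC1=C[C@@H]2OC(C)(C)O[C@@H]2[C@H](OC(=O)c3ccccc3)[C@@H]1O
F8 | step 2 | methyl (5S,6R)-5,6-(isopropylidenedioxy)cyclohexa-1,3-diene-1-carboxylate | COC(=O)C1=CC=C[C@@H]2OC(C)(C)O[C@H]12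
F9 | step 2 | methyl 4-acetoxy-3-hydroxy-5,6-(isopropylidenedioxy)cyclohex-1-ene-1-carboxylate, all-cis | COC(=O)C1=C[C@H](O)[C@H](OC(C)=O)[C@@H]2OC(C)(C)O[C@H]12
F10 | step 2 | methyl 3-acetoxy-4-hydroxy-5,6-(isopropylidenedioxy)cyclohex-1-ene-1-carboxylate, all-cis | COC(=O)C1=C[C@H](OC(C)=O)[C@H](O)[C@@H]2OC(C)(C)O[C@H]12
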